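**Retrosynthetic overview**
- The dihydropyranone is the only ring of the target and is closed last, by ring-closing metathesis of a C6 acrylate onto the C5 allyl group.
- The anti C6'-OAc / C4'-OH pair comes from an Evans–Tishchenko reduction of a C4' ketone directed by the free C6' hydroxyl.
- The C4' carbonyl is a 1,3-dithiane acyl anion used as a linchpin: C4'–C5' by opening (R)-styryloxirane, a 1,4-Brook relay, then C4'–C3' by SN2' attack on a vinyl epoxide. That attack creates the E-C1'=C2' alkene and frees O6, which is trapped as the acrylate.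
- The two oxiranes come from cinnamaldehyde (Corey–Chaykovsky, hydrolytic kinetic resolution) and pent-4-enal (organocatalytic α-chlorination, vinyl Grignard, ring closure).
- Ring order: transient oxiranes, then the purchased dithiane as a removable mask, then the dihydropyranone last.

Assumption: the lactone is numbered C2–C6 and the side chain C1'–C8', so the target is (6S)-6-[(1E,4R,6S,7E)-6-acetoxy-4-hydroxy-8-phenylocta-1,7-dienyl]-5,6-dihydro-2H-pyran-2-one (4',6'-anti); catalyst antipodes are named from recalled precedent [(R,R)-Co(salen) leaves (R)-methyloxirane; (2R,5R)-2,5-diphenylpyrrolidine gives (S)-2-chloroaldehydes; (−)-Ipc2B(allyl) gives (S)-1-phenylbut-3-en-1-ol] and the other antipode is used if a sign proves opposite.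

**Step 1**
Reactants: 1 (E)-cinnamaldehyde
Product: 2 rac-2-[(E)-2-phenylethenyl]oxirane
Conditions: Me3S+ I−, NaH, DMSO/THF, 0 °C → rt
Reagents that add atoms: trimethylsulfonium iodide, C[S+](C)C.[I-]
Why: Corey–Chaykovsky epoxidation, in which the sulfonium methylide adds 1,2 to the enal and the betaine closes to the vinyl epoxide (racemic, no stereocentre set yet).

**Step 2**
Reactants: 2 rac-2-[(E)-2-phenylethenyl]oxirane
Product: 3 (2R)-2-[(E)-2-phenylethenyl]oxirane
Conditions: (R,R)-(salen)Co(III)OAc (0.5–1 mol %), H2O (0.55 equiv), THF, 0 °C → rt; distil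
Reagents that add atoms: none
Why: Jacobsen hydrolytic kinetic resolution, in which the catalyst hydrolyses the (S)-epoxide at its terminal carbon and leaves (R)-3 (future C6') in high ee at about 55 % conversion.

**Step 3**
Reactants: 4 pent-4-enal
Product: 6 (3S,4R)-4-chlorohepta-1,6-dien-3-ol, via (2R)-2-chloropent-4-enal 5 (not isolated)
Conditions: NCS, (2S,5S)-2,5-diphenylpyrrolidine (10 mol %), CH2Cl2, 0 °C → rt; pentane, filter; then CH2=CHMgBr, THF, −78 °C
Reagents that add atoms: N-chlorosuccinimide, O=C1CCC(=O)N1Cl; vinylmagnesium bromide, C=C[Mg]Br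
Why: Enamine-catalysed α-chlorination (Jørgensen type) sets the C–Cl centre (future C6) by catalyst face shielding, and the Grignard adds under Cornforth control (anti major); the carbinol configuration is irrelevant because that carbon becomes sp2 in step 5.

**Step 4**
Reactants: 6 (3S,4R)-4-chlorohepta-1,6-dien-3-ol
Product: 7 (2S,3S)-2-ethenyl-3-(prop-2-en-1-yl)oxirane
Conditions: KOH, EtOH, rt; pentane extraction, careful distillation (volatile)
Reagents that add atoms: none
Why: Intramolecular Williamson SN2 closure of the chlorohydrin with inversion at the chlorine-bearing carbon, turning (R)-C–Cl into the (S)-C–O centre that becomes C6 (the minor cis epoxide from the syn chlorohydrin has the same C6 configuration).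

**Step 5**
Reactants: 8 2-(tert-butyldimethylsilyl)-1,3-dithiane; 3 (2R)-2-[(E)-2-phenylethenyl]oxirane; 7 (2S,3S)-2-ethenyl-3-(prop-2-en-1-yl)oxirane
Product: 13 (4S,5E)-7-{2-[(2S,3E)-2-(tert-butyldimethylsilyloxy)-4-phenylbut-3-en-1-yl]-1,3-dithian-2-yl}hepta-1,5-dien-4-yl prop-2-enoate, via lithiated silyl dithiane 9 (not isolated), via lithium alkoxide adduct 10 (not isolated), via Brook-relayed dithianyl lithium 11 (not isolated), via dienyl lithium alkoxide 12 (not isolated)
Conditions: 8, t-BuLi, Et2O, −78 → −45 °C; 3, −78 → −25 °C; then 7, HMPA/THF, −78 → −20 °C; then CH2=CHCOCl, −78 → 0 °C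
Reagents that add atoms: acryloyl chloride, C=CC(Cl)=O
Why: Proposed new method: a Smith-type anion-relay linchpin coupling (known for 2-silyl-1,3-dithianes and two ordinary epoxides) is extended to a vinyl epoxide as second electrophile and an acylative quench — lithiated 8 opens 3 at its unhindered CH2 (SN2' there would require attack at the phenyl-bearing alkene carbon), HMPA triggers the 1,4-Brook shift that puts TBS on O6' and regenerates a dithianyl acyl anion at C4', and this encumbered 2-alkyl dithianyl lithium attacks the open CH2= terminus of 7 (SN2', the known preference of hindered 2-lithio-1,3-dithianes for vinyl epoxides) through the s-trans conformer to give the E-C1'=C2' alkene, while the oxirane C–O bonds that become C6'–O and C6–O are never broken, so C6' (S) and C6 (S) are carried over with retention.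

**Step 6**
Reactants: 13 (4S,5E)-7-{2-[(2S,3E)-2-(tert-butyldimethylsilyloxy)-4-phenylbut-3-en-1-yl]-1,3-dithian-2-yl}hepta-1,5-dien-4-yl prop-2-enoate
Product: 15 (4S,5E,10S,11E)-10-hydroxy-8-oxo-12-phenyldodeca-1,5,11-trien-4-yl prop-2-enoate, via hydroxy dithiane 14 (not isolated)
Conditions: HF·pyridine, pyridine, THF, 0 °C → rt; then MeCN/H2O 9:1, PhI(OCOCF3)2, 0 °C, 10 min; use at once
Reagents that add atoms: water, O
Why: Fluoride desilylation followed in the same flask by Stork–Zhao hypervalent-iodine oxidative hydrolysis of the dithiane, both pyridine-buffered and fast, so the β,γ-unsaturated ketone is exposed only briefly and no stereocentre is touched.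

**Step 7**
Reactants: 15 (4S,5E,10S,11E)-10-hydroxy-8-oxo-12-phenyldodeca-1,5,11-trien-4-yl prop-2-enoate
Product: 16 (4S,5E,8R,10S,11E)-10-acetoxy-8-hydroxy-12-phenyldodeca-1,5,11-trien-4-yl prop-2-enoate
Conditions: SmI2 (0.3 equiv), CH3CHO (8 equiv), THF, −10 °C
Reagents that add atoms: acetaldehyde, CC=O
Why: Evans–Tishchenko reduction, in which the samarium-bound acetaldehyde hemiacetal on O6' delivers hydride intramolecularly through a chair-like transition state, giving the 1,3-anti (4'R) carbinol and leaving the acetate on O6' only.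

**Step 8**
Reactants: 16 (4S,5E,8R,10S,11E)-10-acetoxy-8-hydroxy-12-phenyldodeca-1,5,11-trien-4-yl prop-2-enoate
Product: 17 (6S)-6-[(1E,4R,6S,7E)-6-acetoxy-4-hydroxy-8-phenylocta-1,7-dien-1-yl]-5,6-dihydro-2H-pyran-2-one
Conditions: Grubbs II (5 mol %), CH2Cl2 (2 mM), 40 °C
Reagents that add atoms: none
Why: Ring-closing metathesis of the acrylate with the terminal allyl alkene gives the six-membered unsaturated lactone with loss of ethene, the internal E-alkene and the styrene being much slower partners.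

**Compound list**
1 | (E)-cinnamaldehyde | O=C/C=C/c1ccccc1 | starting material
2 | rac-2-[(E)-2-phenylethenyl]oxirane | C1OC1/C=C/c1ccccc1 | intermediate
3 | (2R)-2-[(E)-2-phenylethenyl]oxirane | O1[C@H](/C=C/c2ccccc2)C1 | intermediate
4 | pent-4-enal | C=CCCC=O | starting material
5 | (2R)-2-chloropent-4-enal | O=C[C@H](Cl)CC=C | intermediate
6 | (3S,4R)-4-chlorohepta-1,6-dien-3-ol (anti, major; 3R epimer converges) | C=C[C@H](O)[C@H](Cl)CC=C | intermediate
7 | (2S,3S)-2-ethenyl-3-(prop-2-en-1-yl)oxirane (trans, major; C2 epimer converges) | C=C[C@@H]1O[C@H]1CC=C | intermediate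
8 | 2-(tert-butyldimethylsilyl)-1,3-dithiane | CC(C)(C)[Si](C)(C)C1SCCCS1 | starting material
9 | 2-lithio-2-(tert-butyldimethylsilyl)-1,3-dithiane | [Li]C1([Si](C)(C)C(C)(C)C)SCCCS1 | intermediate
10 | lithium (2S,3E)-1-[2-(tert-butyldimethylsilyl)-1,3-dithian-2-yl]-4-phenylbut-3-en-2-olate | [Li+].[O-][C@@H](CC1([Si](C)(C)C(C)(C)C)SCCCS1)/C=C/c1ccccc1 | intermediate
11 | 2-lithio-2-[(2S,3E)-2-(tert-butyldimethylsilyloxy)-4-phenylbut-3-en-1-yl]-1,3-dithiane | [Li]C1(C[C@H](O[Si](C)(C)C(C)(C)C)/C=C/c2ccccc2)SCCCS1 | intermediate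
12 | lithium (4S,5E)-7-{2-[(2S,3E)-2-(tert-butyldimethylsilyloxy)-4-phenylbut-3-en-1-yl]-1,3-dithian-2-yl}hepta-1,5-dien-4-olate | [Li+].[O-][C@@H](CC=C)/C=C/CC1(C[C@H](O[Si](C)(C)C(C)(C)C)/C=C/c2ccccc2)SCCCS1 | intermediate
13 | (4S,5E)-7-{2-[(2S,3E)-2-(tert-butyldimethylsilyloxy)-4-phenylbut-3-en-1-yl]-1,3-dithian-2-yl}hepta-1,5-dien-4-yl prop-2-enoate | C=CC(=O)O[C@@H](CC=C)/C=C/CC1(C[C@H](O[Si](C)(C)C(C)(C)C)/C=C/c2ccccc2)SCCCS1 | intermediate
14 | (4S,5E)-7-{2-[(2S,3E)-2-hydroxy-4-phenylbut-3-en-1-yl]-1,3-dithian-2-yl}hepta-1,5-dien-4-yl prop-2-enoate | C=CC(=O)O[C@@H](CC=C)/C=C/CC1(C[C@H](O)/C=C/c2ccccc2)SCCCS1 | intermediate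
15 | (4S,5E,10S,11E)-10-hydroxy-8-oxo-12-phenyldodeca-1,5,11-trien-4-yl prop-2-enoate | C=CC(=O)O[C@@H](CC=C)/C=C/CC(=O)C[C@H](O)/C=C/c1ccccc1 | intermediate
16 | (4S,5E,8R,10S,11E)-10-acetoxy-8-hydroxy-12-phenyldodeca-1,5,11-trien-4-yl prop-2-enoate | C=CC(=O)O[C@@H](CC=C)/C=C/C[C@@H](O)C[C@H](OC(C)=O)/C=C/c1ccccc1 | intermediate
17 | (6S)-6-[(1E,4R,6S,7E)-6-acetoxy-4-hydroxy-8-phenylocta-1,7-dien-1-yl]-5,6-dihydro-2H-pyran-2-one | CC(=O)O[C@H](/C=C/c1ccccc1)C[C@H](O)C/C=C/[C@@H]1CC=CC(=O)O1 | target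

**Step count:** 8 steps in total; longest linear sequence 6 steps (1 → 2 → 3 → 13 → 15 → 16 → 17, or equally 4 → 6 → 7 → 13 → 15 → 16 → 17).

**The three steps most likely to fail**

Step 5 (relay coupling). The risks are SN2 instead of SN2' attack on 7, E/Z leakage, mistimed Brook shift and the acylative quench. The fallback sets out from 8 and 3 and comes back at 13; it makes the C3'–C4' bond by plain SN2 and sets C6 by reagent control instead of by the vinyl epoxide. Carbanion 11 is generated as in step 5 and alkylated with excess (E)-1,4-dibromobut-2-ene to give 2-[(2E)-4-bromobut-2-en-1-yl]-2-[(2S,3E)-2-(tert-butyldimethylsilyloxy)-4-phenylbut-3-en-1-yl]-1,3-dithiane F1. Ganem oxidation (Me3NO, DMSO) converts the allylic bromide into (2E)-4-{2-[(2S,3E)-2-(tert-butyldimethylsilyloxy)-4-phenylbut-3-en-1-yl]-1,3-dithian-2-yl}but-2-enal F2. Brown allylation with (−)-Ipc2B(allyl) at −78 °C (ethanolamine work-up, no peroxide because of the sulfur) gives (4S,5E)-7-{2-[(2S,3E)-2-(tert-butyldimethylsilyloxy)-4-phenylbut-3-en-1-yl]-1,3-dithian-2-yl}hepta-1,5-dien-4-ol F3, and acryloyl chloride/Et3N/DMAP returns 13.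

Step 6 (unmasking). Ketone 15 is a β,γ-unsaturated ketone with an allylic acyloxy group in the δ position, so it can conjugate or expel acrylate. The fallback sets out from 8 and 3 and comes back at 17; it never makes such a ketone, because the C6 oxygen arrives only in the last step and the C1'=C2' bond is made by cross-metathesis.
- Carbanion 11 is quenched with allyl bromide to give 2-[(2S,3E)-2-(tert-butyldimethylsilyloxy)-4-phenylbut-3-en-1-yl]-2-(prop-2-en-1-yl)-1,3-dithiane F4.
- HF·pyridine gives (2S,3E)-4-phenyl-1-[2-(prop-2-en-1-yl)-1,3-dithian-2-yl]but-3-en-2-ol F5, which PhI(OCOCF3)2 in the same flask converts into (6S,7E)-6-hydroxy-8-phenylocta-1,7-dien-4-one F6.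
- Evans–Tishchenko reduction with acetaldehyde/SmI2 gives (1E,3S,5R)-5-hydroxy-1-phenylocta-1,7-dien-3-yl acetate F7.
- Separately, acrolein and (−)-Ipc2B(allyl) give (3S)-hexa-1,5-dien-3-ol F8, acryloyl chloride gives (3S)-hexa-1,5-dien-3-yl prop-2-enoate F9, and ring-closing metathesis gives (6S)-6-ethenyl-5,6-dihydro-2H-pyran-2-one F10.
- Cross-metathesis of F7 with F10 (Hoveyda–Grubbs II) gives 17.

Step 7 (Evans–Tishchenko on an acrylate-bearing, fragile ketone). Samarium may engage the acrylate or conversion may stall. The fallback sets out from 15 and comes back at 16; it separates reduction from acylation. Saksena–Evans reduction with Me4NBH(OAc)3 in MeCN/AcOH at −35 °C (external hydride, 1,3-anti) gives (4S,5E,8R,10S,11E)-8,10-dihydroxy-12-phenyldodeca-1,5,11-trien-4-yl prop-2-enoate F11. Catalyst-controlled site-selective acetylation follows, using Ac2O, i-Pr2NEt and the matched enantiomer of a Birman amidine acyl-transfer catalyst, which acylates carbinols next to a π-system; this should take the styryl carbinol in preference to the C8 carbinol and give 16.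

**Further compounds**
F1 | step 5 | 2-[(2E)-4-bromobut-2-en-1-yl]-2-[(2S,3E)-2-(tert-butyldimethylsilyloxy)-4-phenylbut-3-en-1-yl]-1,3-dithiane | BrC/C=C/CC1(C[C@H](O[Si](C)(C)C(C)(C)C)/C=C/c2ccccc2)SCCCS1
F2 | step 5 | (2E)-4-{2-[(2S,3E)-2-(tert-butyldimethylsilyloxy)-4-phenylbut-3-en-1-yl]-1,3-dithian-2-yl}but-2-enal | O=C/C=C/CC1(C[C@H](O[Si](C)(C)C(C)(C)C)/C=C/c2ccccc2)SCCCS1
F3 | step 5 | (4S,5E)-7-{2-[(2S,3E)-2-(tert-butyldimethylsilyloxy)-4-phenylbut-3-en-1-yl]-1,3-dithian-2-yl}hepta-1,5-dien-4-ol | O[C@@H](CC=C)/C=C/CC1(C[C@H](O[Si](C)(C)C(C)(C)C)/C=C/c2ccccc2)SCCCS1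
F4 | step 6 | 2-[(2S,3E)-2-(tert-butyldimethylsilyloxy)-4-phenylbut-3-en-1-yl]-2-(prop-2-en-1-yl)-1,3-dithiane | C=CCC1(C[C@H](O[Si](C)(C)C(C)(C)C)/C=C/c2ccccc2)SCCCS1
F5 | step 6 | (2S,3E)-4-phenyl-1-[2-(prop-2-en-1-yl)-1,3-dithian-2-yl]but-3-en-2-ol | C=CCC1(C[C@H](O)/C=C/c2ccccc2)SCCCS1
F6 | step 6 | (6S,7E)-6-hydroxy-8-phenylocta-1,7-dien-4-one | C=CCC(=O)C[C@H](O)/C=C/c1ccccc1
F7 | step 6 | (1E,3S,5R)-5-hydroxy-1-phenylocta-1,7-dien-3-yl acetate | C=CC[C@@H](O)C[C@H](OC(C)=O)/C=C/c1ccccc1
F8 | step 6 | (3S)-hexa-1,5-dien-3-ol | C=C[C@@H](O)CC=C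
F9 | step 6 | (3S)-hexa-1,5-dien-3-yl prop-2-enoate | C=CC(=O)O[C@H](C=C)CC=C
F10 | step 6 | (6S)-6-ethenyl-5,6-dihydro-2H-pyran-2-one | C=C[C@@H]1CC=CC(=O)O1
F11 | step 7 | (4S,5E,8R,10S,11E)-8,10-dihydroxy-12-phenyldodeca-1,5,11-trien-4-yl prop-2-enoate | C=CC(=O)O[C@@H](CC=C)/C=C/C[C@@H](O)C[C@H](O)/C=C/c1ccccc1
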